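## Retrosynthetic overview
1. Ring B (ten-membered) is closed last. C3=C4 and the C5=C16 methylene come from an ethylene-assisted ene–yne metathesis/RCM of a seco enyne that already carries every heteroatom.
2. Key bond C9–C10: the C9 aldehyde carbon of the lactone half becomes a nucleophilic α-acetoxyalkyl (masked ketyl) radical. It adds to the equally electrophilic enone carbon C10 of ring A. This joins the halves, brings in 9-OAc and sets C9, C10 and C11.
3. Ring A half: asymmetric Birch reductive methylation of a 2-methoxy-5-methylbenzamide (C1), ketone reduction (C14), Felkin vinylation (C2), allylic oxidation (C12).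
4. Ring C half: Sharpless epoxide (C6, C7), dithiane acyl-anion homologation (C9), acylative chloride opening (C6–Cl), intramolecular Reformatsky lactonisation (C8, C17).
5. Ring order: A (from the arene), then C (lactone), then B (macrocycle).

Assumption: atoms carry briarane numbers (C1 quaternary, C2 OAc, C5=C16, C6 Cl, C7–O–C19 lactone, C8 OH, C9 OAc, C12 ketone, C14 butanoate). The Birch alkylation is taken to follow the chelated-enolate model, with CH3 entering anti to the CH2OMe arm, so the (S)-auxiliary gives (R)-C1.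

## Route

Step 1
Reactants: 1 2-methoxy-5-methylbenzoic acid; 2 (S)-2-(methoxymethyl)pyrrolidine
Product: 4 (S)-1-(2-methoxy-5-methylbenzoyl)-2-(methoxymethyl)pyrrolidine, via acid chloride 3 (not isolated)
Conditions: SOCl2, cat. DMF, toluene, 70 °C, evaporate; 2, Et3N, CH2Cl2, 0 °C to rt
Reagents that add atoms: none
Why: Amide formation through the acid chloride (Schotten–Baumann type) attaches the proline-derived auxiliary and creates no new stereocentre.

Step 2
Reactants: 4 (S)-1-(2-methoxy-5-methylbenzoyl)-2-(methoxymethyl)pyrrolidine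
Product: 7 keto amide (1R)-1,3-dimethyl-6-oxocyclohex-2-ene-1-carboxamide of 2, via potassium enolate 5 (not isolated), via methylated diene 6 (not isolated)
Conditions: K (2.3 equiv), t-BuOH (1 equiv), NH3/THF, −78 °C; MeI, −78 °C to rt; then 2 M HCl, MeOH, rt
Reagents that add atoms: iodomethane (CI); water (O)
Why: In this asymmetric Birch reduction–alkylation (Schultz type) the arene is reduced at C1/C12, the K-chelated enolate 5 is methylated anti to the CH2OMe arm to set quaternary C1 as R, and acid hydrolysis of the C14 enol ether gives the ketone while C10=C11 cannot move past quaternary C1.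

Step 3
Reactants: 7 keto amide
Product: 9 (1S,2R)-2-{[(S)-2-(methoxymethyl)pyrrolidin-1-yl]carbonyl}-2,4-dimethylcyclohex-3-en-1-yl butanoate, via lithium alkoxide 8 (not isolated)
Conditions: LiBH(s-Bu)3, THF, −78 °C; then (n-PrCO)2O, DMAP, −78 °C to rt
Reagents that add atoms: butanoic anhydride (CCCC(=O)OC(=O)CCC)
Why: In this diastereoselective ketone reduction with in situ O-acylation the bulky hydride attacks C14 anti to the pseudoaxial carboxamide (on the CH3 face), giving the 14S alkoxide with O cis to C2, which is trapped as the butanoate.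

Step 4
Reactants: 9 butanoate amide
Product: 10 (1S,2R)-2-formyl-2,4-dimethylcyclohex-3-en-1-yl butanoate
Conditions: Cp2Zr(H)Cl (2 equiv), THF, rt; SiO2/H2O
Reagents that add atoms: none
Why: Chemoselective amide-to-aldehyde reduction by hydrozirconation of the amide C=O gives a zirconated hemiaminal that collapses only on work-up, so there is no over-reduction, the ester and the trisubstituted alkene survive, and quaternary C1 cannot epimerise.

Step 5
Reactants: 10 aldehyde
Product: 12 (1S,2R)-2-[(1R)-1-acetoxyprop-2-en-1-yl]-2,4-dimethylcyclohex-3-en-1-yl butanoate, via magnesium alkoxide 11 (not isolated)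
Conditions: CH2=CHMgBr (1.2 equiv), THF, −78 °C; then Ac2O, DMAP, −78 to 0 °C
Reagents that add atoms: vinylmagnesium bromide (C=C[Mg]Br); acetic anhydride (CC(=O)OC(C)=O)
Why: In this Felkin–Anh Grignard addition the C14 branch is the large group anti to the incoming vinyl, the carbonyl O lies next to C10 and the nucleophile passes over CH3, which gives 2R, while low temperature and immediate acetylation suppress attack on or migration of the butanoate.

Step 6
Reactants: 12 diester
Product: 13 ring A enone (1S,2R)-2-[(1R)-1-acetoxyprop-2-en-1-yl]-2,4-dimethyl-5-oxocyclohex-3-en-1-yl butanoate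
Conditions: Mn(OAc)3·2H2O (10 mol %), t-BuOOH (5 equiv, decane), 3 Å MS, EtOAc, rt
Reagents that add atoms: tert-butyl hydroperoxide (CC(C)(C)OO)
Why: In this radical allylic C–H oxidation C12 is the only ring allylic CH2, the delocalised radical is oxygenated at C12 and not at neopentyl C10, the electron-poor C2–H is left alone, and the neutral medium spares the β-acyloxy ketone.

Step 7
Reactants: 14 (E)-pent-2-en-4-yn-1-ol
Product: 15 [(2R,3R)-3-ethynyloxiran-2-yl]methanol
Conditions: Ti(OiPr)4 (10 mol %), D-(−)-diethyl tartrate (12 mol %), t-BuOOH (2 equiv), 4 Å MS, CH2Cl2, −20 °C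
Reagents that add atoms: tert-butyl hydroperoxide (CC(C)(C)OO)
Why: Katsuki–Sharpless asymmetric epoxidation with the D-(−)-tartrate gives the (2R,3R) trans-epoxide, which fixes C7 and, before its later inversion, C6.

Step 8
Reactants: 15 epoxy alcohol
Product: 16 (2S,3R)-3-ethynyloxirane-2-carbaldehyde
Conditions: TEMPO (10 mol %), PhI(OAc)2 (1.1 equiv), CH2Cl2, 0 °C to rt
Reagents that add atoms: none
Why: Oxoammonium (TEMPO) oxidation stops at the aldehyde under near-neutral conditions, so the epoxide and C7 are untouched.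

Step 9
Reactants: 16 epoxy aldehyde; 17 1,3-dithiane
Product: 19 (1,3-dithian-2-yl)[(2R,3R)-3-ethynyloxiran-2-yl]methanol (carbinol epimers), via 2-lithio-1,3-dithiane 18 (not isolated)
Conditions: 17 (2.2 equiv), n-BuLi (2.1 equiv), THF, −30 °C; 16, −78 °C; H2O
Reagents that add atoms: none
Why: Corey–Seebach acyl-anion addition brings in C9 as a masked aldehyde, the excess reagent covers the acidic alkyne H, the epoxide is not opened at −78 °C, and the new carbinol centre is erased in the next step.

Step 10
Reactants: 19 dithianyl carbinol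
Product: 20 (1,3-dithian-2-yl)[(2S,3R)-3-ethynyloxiran-2-yl]methanone
Conditions: Dess–Martin periodinane, CH2Cl2, 0 °C
Reagents that add atoms: none
Why: Dess–Martin oxidation gives the C8 ketone without touching the sulfides, the epoxide or the enolisable C7–H.

Step 11
Reactants: 20 epoxy ketone; 21 2-bromopropanoyl chloride (racemic)
Product: 22 (2R,3S)-3-chloro-1-(1,3-dithian-2-yl)-1-oxopent-4-yn-2-yl 2-bromopropanoate (epimers at CHBr)
Conditions: 21 (1.2 equiv), CoCl2 (5 mol %), CH2Cl2/MeCN, 0 °C to rt
Reagents that add atoms: none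
Why: In this Lewis-acid-catalysed acylative epoxide opening (chlorohydrin ester formation) the O-acylated oxonium is opened by chloride in SN2 fashion at propargylic C6, away from electron-poor and hindered C7, so C6 inverts to 6S, C7 is retained, and Cl plus the C17–C19 unit arrive in one step.

Step 12
Reactants: 22 chloro bromo ester
Product: 24 (3R,4S,5R)-5-[(1S)-1-chloroprop-2-yn-1-yl]-4-(1,3-dithian-2-yl)-4-hydroxy-3-methyloxolan-2-one, via zinc enolate 23 (not isolated)
Conditions: Zn dust (1.5 equiv, TMSCl-activated), THF, 0 °C; pH 7 buffer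
Reagents that add atoms: none
Why: In this intramolecular Reformatsky reaction Zn inserts into C–Br faster than into the propargylic C–Cl, and the weakly basic enolate closes the five-membered ring on the C8 ketone with the bulky dithianyl group trans to the C7 side chain and the C17 methyl trans to the dithianyl group, which sets C8 and C17 in the all-trans lactone.

Step 13
Reactants: 24 dithianyl lactone
Product: 25 ring C aldehyde (2R,3S,4R)-2-[(1S)-1-chloroprop-2-yn-1-yl]-3-hydroxy-4-methyl-5-oxooxolane-3-carbaldehyde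
Conditions: PhI(OCOCF3)2 (1.5 equiv), MeCN/H2O 9:1, 0 °C
Reagents that add atoms: water (O)
Why: Oxidative dithiane hydrolysis with a hypervalent iodine reagent is fast and non-basic, so the lactone, chloride, alkyne and tertiary alcohol survive and quaternary C8 cannot epimerise.

Step 14
Reactants: 25 ring C aldehyde; 13 ring A enone (1.5 equiv)
Product: 27 seco enyne (1R,2R,6S,7R,8R,9R,10S,11R,14S,17R), via acetoxy iodide 26 (not isolated)
Conditions: AcI (1.1 equiv), Zn(OTf)2 (2 mol %), CH2Cl2, 0 °C; then 13, Mn2(CO)10 (10 mol %), Hantzsch ester (1.5 equiv), 2,6-lutidine (1.2 equiv), blue LED, 20 °C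
Reagents that add atoms: acetyl iodide (CC(=O)I)
Why: Proposed new method: acetyl iodide adds across the C9 aldehyde to give the weak-C–I acetoxy iodide 26, the Mn(CO)5 radical from photolysis of Mn2(CO)10 abstracts iodine, and the nucleophilic, non-basic α-acetoxyalkyl radical (a ketyl equivalent that does not expel 8-OH and whose 5-exo attack on its own alkyne would need a trans-fused bicyclo[3.3.0] ring) undergoes Giese addition to C10 axially, anti to the C2 side chain and trans to the C14 ester (10S), with C8 anti to C1 and the acetoxy oxygen over the flat enone rather than against C15H3 (9R, the least secure centre), after which the tertiary C11 radical takes H from the Hantzsch ester on the open α face (11R, CH3 cis to C9) and the dihydropyridyl radical returns Mn(CO)5I to the chain; the closest known reaction types are manganese-carbonyl atom-transfer generation of ketyl-type radicals from aldehyde-derived α-acetoxy iodides and manganese-catalysed reductive Giese additions of alkyl iodides.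

Step 15
Reactants: 27 seco enyne
Product: 29 target CNP0283653.2, via seco triene 28 (not isolated)
Conditions: second-generation Grubbs catalyst (10 mol %), ethylene (1 atm), CH2Cl2, 25 °C; then Ar sparge, toluene (0.5 mM), second-generation Hoveyda–Grubbs catalyst (15 mol %), 1,4-benzoquinone (20 mol %), 80 °C
Reagents that add atoms: ethene (C=C)
Why: In this tandem ene–yne cross-metathesis with ethylene followed by ring-closing metathesis the alkyne first becomes the 2-substituted butadiene 28 (creating C5=C16), and its monosubstituted vinyl then closes on the C3 vinyl under reversible conditions that favour the E C3=C4 alkene of the s-trans diene in the trans-fused ten-membered ring, while the neutral medium leaves C11, the chloride and all esters untouched.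

## Compound list
1 | 2-methoxy-5-methylbenzoic acid | COc1ccc(C)cc1C(=O)O | starting material
2 | (S)-2-(methoxymethyl)pyrrolidine | COC[C@@H]1CCCN1 | starting material
3 | 2-methoxy-5-methylbenzoyl chloride | COc1ccc(C)cc1C(=O)Cl | intermediate
4 | (S)-1-(2-methoxy-5-methylbenzoyl)-2-(methoxymethyl)pyrrolidine | COc1ccc(C)cc1C(=O)N1CCC[C@H]1COC | intermediate
5 | potassium amide enolate of the 1,4-dihydroarene | COC1=CCC(C)=CC1=C([O-])N1CCC[C@H]1COC.[K+] | intermediate
6 | (1R)-2-methoxy-1,5-dimethylcyclohexa-2,5-diene-1-carboxamide of 2 | O=C(N1CCC[C@H]1COC)[C@]2(C)C=C(C)CC=C2OC | intermediate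
7 | (1R)-1,3-dimethyl-6-oxocyclohex-2-ene-1-carboxamide of 2 | O=C(N1CCC[C@H]1COC)[C@]2(C)C=C(C)CCC2=O | intermediate
8 | lithium (1R,6S)-alkoxide of the reduced keto amide | O=C(N1CCC[C@H]1COC)[C@]2(C)C=C(C)CC[C@@H]2[O-].[Li+] | intermediate
9 | (1S,2R)-2-{[(S)-2-(methoxymethyl)pyrrolidin-1-yl]carbonyl}-2,4-dimethylcyclohex-3-en-1-yl butanoate | O=C(N1CCC[C@H]1COC)[C@]2(C)C=C(C)CC[C@@H]2OC(=O)CCC | intermediate
10 | (1S,2R)-2-formyl-2,4-dimethylcyclohex-3-en-1-yl butanoate | O=C[C@]1(C)C=C(C)CC[C@@H]1OC(=O)CCC | intermediate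
11 | bromomagnesium (2R)-alkoxide of the vinyl carbinol | C=C[C@@H](O[Mg]Br)[C@]1(C)C=C(C)CC[C@@H]1OC(=O)CCC | intermediate
12 | (1S,2R)-2-[(1R)-1-acetoxyprop-2-en-1-yl]-2,4-dimethylcyclohex-3-en-1-yl butanoate | C=C[C@@H](OC(C)=O)[C@]1(C)C=C(C)CC[C@@H]1OC(=O)CCC | intermediate
13 | ring A enone, (1S,2R)-2-[(1R)-1-acetoxyprop-2-en-1-yl]-2,4-dimethyl-5-oxocyclohex-3-en-1-yl butanoate | C=C[C@@H](OC(C)=O)[C@]1(C)C=C(C)C(=O)C[C@@H]1OC(=O)CCC | intermediate
14 | (E)-pent-2-en-4-yn-1-ol | C#C/C=C/CO | starting material
15 | [(2R,3R)-3-ethynyloxiran-2-yl]methanol | OC[C@H]1O[C@@H]1C#C | intermediate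
16 | (2S,3R)-3-ethynyloxirane-2-carbaldehyde | O=C[C@H]1O[C@@H]1C#C | intermediate
17 | 1,3-dithiane | C1CSCSC1 | starting material
18 | 2-lithio-1,3-dithiane | [Li]C1SCCCS1 | intermediate
19 | (1,3-dithian-2-yl)[(2R,3R)-3-ethynyloxiran-2-yl]methanol, carbinol epimers | OC(C1SCCCS1)[C@H]2O[C@@H]2C#C | intermediate
20 | (1,3-dithian-2-yl)[(2S,3R)-3-ethynyloxiran-2-yl]methanone | O=C(C1SCCCS1)[C@H]2O[C@@H]2C#C | intermediate
21 | 2-bromopropanoyl chloride (racemic) | CC(Br)C(=O)Cl | starting material
22 | (2R,3S)-3-chloro-1-(1,3-dithian-2-yl)-1-oxopent-4-yn-2-yl 2-bromopropanoate | O=C(C1SCCCS1)[C@@H](OC(=O)C(C)Br)[C@H](C#C)Cl | intermediate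
23 | bromozinc ester enolate of 22 | O=C(C1SCCCS1)[C@@H](OC(O[Zn]Br)=CC)[C@H](C#C)Cl | intermediate
24 | (3R,4S,5R)-5-[(1S)-1-chloroprop-2-yn-1-yl]-4-(1,3-dithian-2-yl)-4-hydroxy-3-methyloxolan-2-one | C1CSC(SC1)[C@]2(O)[C@@H](C)C(=O)O[C@H]2[C@H](C#C)Cl | intermediate
25 | ring C aldehyde, (2R,3S,4R)-2-[(1S)-1-chloroprop-2-yn-1-yl]-3-hydroxy-4-methyl-5-oxooxolane-3-carbaldehyde | O=C[C@]1(O)[C@@H](C)C(=O)O[C@H]1[C@H](C#C)Cl | intermediate
26 | acetoxy(iodo)methyl lactone from 25 (C9 epimers) | CC(=O)OC(I)[C@]1(O)[C@@H](C)C(=O)O[C@H]1[C@H](C#C)Cl | intermediate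
27 | seco enyne: ring A ketone with the (1R)-1-acetoxyallyl group on C1 and the (R)-acetoxy(lactonyl)methyl group on C10, C6 bearing Cl and ethynyl | C=C[C@@H](OC(C)=O)[C@]1(C)[C@@H]([C@@H](OC(C)=O)[C@]2(O)[C@@H](C)C(=O)O[C@H]2[C@H](C#C)Cl)[C@@H](C)C(=O)C[C@@H]1OC(=O)CCC | intermediate
28 | seco triene: 27 with the ethynyl group turned into buta-1,3-dien-2-yl | C=C[C@@H](OC(C)=O)[C@]1(C)[C@@H]([C@@H](OC(C)=O)[C@]2(O)[C@@H](C)C(=O)O[C@H]2[C@H](C(=C)C=C)Cl)[C@@H](C)C(=O)C[C@@H]1OC(=O)CCC | intermediate
29 | CNP0283653.2, (1R,2R,3E,6S,7R,8R,9R,10S,11R,14S,17R)-briarane | C=C1/C=C/[C@@H](OC(C)=O)[C@]2(C)[C@@H]([C@@H](OC(C)=O)[C@]3(O)[C@@H](C)C(=O)O[C@H]3[C@H]1Cl)[C@@H](C)C(=O)C[C@@H]2OC(=O)CCC | target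

## Step count and risks
Total steps: 15. Longest linear sequence: 9 (steps 7–15). The ring A branch is 8 steps (steps 1–6, 14, 15).

**Step 14** is the most likely to fail.
- C10 is flanked by quaternary C1.
- The radical may add to alkynes.
- The face of the planar C9 radical is only weakly biased.

The fallback sets out from 13 and 25 and comes back at 27. It replaces the radical by a polar Breslow acyl anion. A thiazolium-carbene Stetter reaction (3-benzyl-5-(2-hydroxyethyl)-4-methylthiazolium chloride, i-Pr2NEt, dioxane, 60 °C) gives the 9-oxo seco enyne F1. Reduction with Me4NBH(OAc)3, bound to and delivered from the 8-OH so that the C12 ketone is spared, gives the 9-hydroxy seco enyne F2. Ac2O/pyridine then acetylates only the secondary 9-OH to give 27.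

**Step 15** carries the strain of the ten-membered ring, the hindered C3 vinyl group and the uncertain E/Z outcome. The fallback sets out from 13 and 25 and comes back at 29. It swaps the order of the two unions.
- Intermolecular ene–yne cross-metathesis (second-generation Hoveyda–Grubbs catalyst, ethylene, CH2Cl2) first gives the open-chain (3E)-diene aldehyde F3.
- Acetyl iodide turns F3 into the acetoxy iodide F4.
- Ring B is then closed through the C9–C10 bond under the step 14 conditions at 1 mM.

**Step 12** may suffer zinc-induced loss of the vicinal chloride/ester pair or proton transfer from C7–H. The fallback sets out from 20 and comes back at 24. It builds C8–C17 before the chloride is present.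
- The lithium enolate of tert-butyl propanoate (LiN(i-Pr)2, THF, −78 °C, 2.2 equiv) adds to the epoxy ketone under chelation control to give the tert-butyl aldol adduct F5.
- TiCl(OiPr)3 opens this 2,3-epoxy alcohol with chloride at C6.
- The freed C7 alkoxide lactonises to 24.

## Further compounds
F1 | step 14 | 9-oxo seco enyne (1,4-diketone) | C=C[C@@H](OC(C)=O)[C@]1(C)[C@@H](C(=O)[C@]2(O)[C@@H](C)C(=O)O[C@H]2[C@H](C#C)Cl)[C@@H](C)C(=O)C[C@@H]1OC(=O)CCC
F2 | step 14 | 9-hydroxy seco enyne | C=C[C@@H](OC(C)=O)[C@]1(C)[C@@H]([C@@H](O)[C@]2(O)[C@@H](C)C(=O)O[C@H]2[C@H](C#C)Cl)[C@@H](C)C(=O)C[C@@H]1OC(=O)CCC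
F3 | step 15 | open-chain (3E)-3,5(16)-diene 9-aldehyde | C=C(/C=C/[C@@H](OC(C)=O)[C@]1(C)C=C(C)C(=O)C[C@@H]1OC(=O)CCC)[C@H](Cl)[C@@H]2OC(=O)[C@H](C)[C@@]2(O)C=O
F4 | step 15 | 9-acetoxy-9-iodide of F3 | C=C(/C=C/[C@@H](OC(C)=O)[C@]1(C)C=C(C)C(=O)C[C@@H]1OC(=O)CCC)[C@H](Cl)[C@@H]2OC(=O)[C@H](C)[C@@]2(O)C(I)OC(C)=O
F5 | step 12 | tert-butyl (2R,3S)-3-(1,3-dithian-2-yl)-3-[(2R,3R)-3-ethynyloxiran-2-yl]-3-hydroxy-2-methylpropanoate | CC(C)(C)OC(=O)[C@H](C)[C@@](O)(C1SCCCS1)[C@H]2O[C@@H]2C#C
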